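## Retrosynthetic overview

1. Ring D is opened last, at C13–C18: a tertiary C13 radical (from a tertiary methyl oxalate) closes 6-exo onto the ring-E alkene C18=C19. This works because ring D is bracketed by the quaternary carbons C14 (ring C) and C17 (ring E), and both allylic carbons of that alkene (C17, C20) are quaternary.
2. The benzodioxane is cut at its two alkyl C–O bonds: O–C3′ (Mitsunobu inversion) and O–C4′ (capture of the C1′–C5′–C4′ allyl cation). This joins a catechol carrying rings A–C and E to a guaiane 1′,3′-diol.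
3. The 13,18-seco skeleton is cut at C14–C15: reductive alkylation of a tricyclic enone (rings A–C, from a 2-tetralone by chiral-imine Robinson annulation) with a ring-E iodide (asymmetric Diels–Alder, then Ireland–Claisen for C17).
4. The guaiane diol comes from (S)-carvone by one-carbon ring expansion, cyclopentenone annulation, γ-hydroxylation and CBS reduction (sets C3′).
5. Order of ring formation: A (starting arene), B, C; E; seven-membered, then five-membered guaiane ring; dioxane; D last.

Key step: step 26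

Remark: the triterpenoid half is numbered as in 24-nor-friedelanes (pristimerin), the guaiane half with primed guaiane numbers; where a chiral catalyst or auxiliary is named, the enantiomer given is the one expected from the accepted stereochemical model.

## Route

Step 1
Reactants: 1 2,3-dimethoxytoluene; 2 succinic anhydride
Product: 3 4-(3,4-dimethoxy-2-methylphenyl)-4-oxobutanoic acid
Conditions: AlCl3 (2.2 equiv), CH2Cl2, 0 °C to rt; aq. HCl
Reagents that add atoms: none
Why: Friedel–Crafts acylation; the unhindered, coplanar 3-methoxy group directs para (ortho to the methyl), which places the later ring B next to the aryl methyl.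

Step 2
Reactants: 3 4-(3,4-dimethoxy-2-methylphenyl)-4-oxobutanoic acid
Product: 4 4-(3,4-dimethoxy-2-methylphenyl)butanoic acid
Conditions: H2 (4 atm), Pd/C (10 wt % Pd), AcOH, HClO4 (cat.), 50 °C
Reagents that add atoms: none
Why: benzylic hydrogenolysis of an electron-rich aryl ketone (via the benzylic alcohol) to the methylene.

Step 3
Reactants: 4 4-(3,4-dimethoxy-2-methylphenyl)butanoic acid
Product: 5 6,7-dimethoxy-5-methyl-3,4-dihydronaphthalen-1(2H)-one
Conditions: P2O5 in MeSO3H, 50 °C
Reagents that add atoms: none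
Why: intramolecular Friedel–Crafts acylation closes ring B at the only free ortho position, which is para to a methoxy group.

Step 4
Reactants: 5 6,7-dimethoxy-5-methyl-3,4-dihydronaphthalen-1(2H)-one
Product: 7 6,7-dimethoxy-4,8-dimethyl-1,2-dihydronaphthalene, via tertiary benzylic alcohol 6 (not isolated)
Conditions: MeMgBr, THF, 0 °C; then p-TsOH (cat.), toluene, 80 °C
Reagents that add atoms: methylmagnesium bromide C[Mg]Br
Why: Grignard 1,2-addition followed by acid-catalysed dehydration of the tertiary benzylic alcohol to the conjugated endocyclic alkene (this installs the future C9 methyl).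

Step 5
Reactants: 7 6,7-dimethoxy-4,8-dimethyl-1,2-dihydronaphthalene
Product: 9 6,7-dimethoxy-1,5-dimethyl-3,4-dihydronaphthalen-2(1H)-one (racemic), via epoxide 8 (not isolated)
Conditions: mCPBA, NaHCO3, CH2Cl2, 0 °C; then ZnI2 (cat.), benzene, rt
Reagents that add atoms: mCPBA OOC(=O)c1cccc(Cl)c1
Why: Prilezhaev epoxidation, then Lewis-acid epoxide-to-ketone (Meinwald) rearrangement through the tertiary benzylic cation with a 1,2-hydride shift, a 1,2-carbonyl transposition to the 1-methyl-2-tetralone.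

Step 6
Reactants: 9 6,7-dimethoxy-1,5-dimethyl-3,4-dihydronaphthalen-2(1H)-one; 10 (S)-1-phenylethylamine; 11 pent-1-en-3-one
Product: 14 (S)-6,7-dimethoxy-1,5-dimethyl-1-(3-oxopentyl)-3,4-dihydronaphthalen-2(1H)-one, via ketimine 12 (not isolated), via Michael-adduct ketimine 13 (not isolated)
Conditions: 10, p-TsOH (cat.), toluene, reflux with water removal; then 11, THF, rt; then 20 % aq. AcOH, rt
Reagents that add atoms: water O
Why: chiral-imine (deracemizing) Michael addition; both enantiomers of 9 converge on the aryl-conjugated secondary enamine, which adds to the enone through a cyclic aza-ene-like transition state on the face anti to the phenyl group and so sets the benzylic quaternary C9 (9β-methyl).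

Step 7
Reactants: 14 (S)-6,7-dimethoxy-1,5-dimethyl-1-(3-oxopentyl)-3,4-dihydronaphthalen-2(1H)-one
Product: 15 (R)-6,7-dimethoxy-1,4a,8-trimethyl-4,4a,9,10-tetrahydrophenanthren-2(3H)-one
Conditions: NaOMe, MeOH, 60 °C
Reagents that add atoms: none
Why: intramolecular aldol condensation (second stage of the Robinson annulation) closes ring C and gives the C13 ketone and C14 methyl as an enone; no new stereocentre.

Step 8
Reactants: 16 3-methylbut-2-enal
Product: 17 (E)-3-methylbuta-1,3-dien-1-yl acetate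
Conditions: Ac2O, Et3N, DMAP (cat.), 80 °C; distillation
Reagents that add atoms: acetic anhydride CC(=O)OC(C)=O
Why: O-acetylation of the extended dienolate (dienol acetate formation); the E isomer, the reactive diene, should predominate.

Step 9
Reactants: 17 (E)-3-methylbuta-1,3-dien-1-yl acetate; 18 methacrolein
Product: 19 (1S,6R)-6-formyl-3,6-dimethylcyclohex-2-en-1-yl acetate
Conditions: (R)-3,3-diphenyl-1-(o-tolyl)tetrahydro-1H,3H-pyrrolo[1,2-c][1,3,2]oxazaborole protonated with Tf2NH (10 mol %), CH2Cl2, −78 °C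
Reagents that add atoms: none
Why: catalytic enantioselective Diels–Alder reaction closes ring E; the 1-acetoxy group ("ortho") and the 3-methyl group ("para") reinforce one regiochemistry, the formyl group adds endo (acetoxy cis to formyl), and the chiral oxazaborolidinium shields one face of bound methacrolein, setting C20 (quaternary) and C19.

Step 10
Reactants: 19 (1S,6R)-6-formyl-3,6-dimethylcyclohex-2-en-1-yl acetate
Product: 21 methyl (1R,2S)-2-acetoxy-1,4-dimethylcyclohex-3-ene-1-carboxylate, via carboxylic acid 20 (not isolated)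
Conditions: NaClO2, NaH2PO4, 2-methyl-2-butene, t-BuOH/H2O, 0 °C; then Me3SiCHN2, toluene/MeOH, 0 °C
Reagents that add atoms: sodium chlorite [Na+].[O-]Cl=O; (trimethylsilyl)diazomethane C[Si](C)(C)C=[N+]=[N-]
Why: Pinnick oxidation of the non-enolizable aldehyde and diazoalkane esterification; the quaternary centre cannot epimerize.

Step 11
Reactants: 21 methyl (1R,2S)-2-acetoxy-1,4-dimethylcyclohex-3-ene-1-carboxylate
Product: 24 2-[(1R,4R)-4-(methoxycarbonyl)-1,4-dimethylcyclohex-2-en-1-yl]acetic acid, via silyl ketene acetal 22 (not isolated), via trimethylsilyl ester 23 (not isolated)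
Conditions: LiN(i-Pr)2, Me3SiCl, THF, −78 °C; then reflux; then dilute aq. HCl
Reagents that add atoms: none
Why: Ireland–Claisen rearrangement; the suprafacial [3,3] shift forms the C17–C16 bond on the face that carried the acetoxy group, so the quaternary C17 gets its two-carbon arm cis to the C20 ester (17β- and 20β-methyls cis) and the alkene moves to C18=C19; the tertiary ester has no α-hydrogen.

Step 12
Reactants: 24 2-[(1R,4R)-4-(methoxycarbonyl)-1,4-dimethylcyclohex-2-en-1-yl]acetic acid
Product: 25 methyl (1R,4R)-4-(2-hydroxyethyl)-1,4-dimethylcyclohex-2-ene-1-carboxylate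
Conditions: BH3·SMe2 (1.1 equiv), THF, 0 °C
Reagents that add atoms: none
Why: chemoselective borane reduction of the carboxylic acid; the hindered tertiary ester and the alkene flanked by two quaternary carbons should react far more slowly.

Step 13
Reactants: 25 methyl (1R,4R)-4-(2-hydroxyethyl)-1,4-dimethylcyclohex-2-ene-1-carboxylate
Product: 26 methyl (1R,4R)-4-(2-iodoethyl)-1,4-dimethylcyclohex-2-ene-1-carboxylate
Conditions: I2, PPh3, imidazole, CH2Cl2, 0 °C
Reagents that add atoms: iodine II
Why: Appel-type iodination of the unhindered primary alcohol.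

Step 14
Reactants: 15 (R)-6,7-dimethoxy-1,4a,8-trimethyl-4,4a,9,10-tetrahydrophenanthren-2(3H)-one; 26 methyl (1R,4R)-4-(2-iodoethyl)-1,4-dimethylcyclohex-2-ene-1-carboxylate
Product: 28 methyl 2,3-dimethoxy-13-oxo-13,18-seco-24,27-dinorfriedela-1,3,5(10),18-tetraen-29-oate (8α-H; 9β,14β,17β,20β-methyls), via lithium enolate 27 (not isolated)
Conditions: Li (2.2 equiv), liquid NH3, THF, t-BuOH (1 equiv), −78 °C; isoprene; NH3 removed; then 26, THF/DMPU, −20 °C to rt
Reagents that add atoms: none
Why: dissolving-metal enone reduction with enolate trapping (Birch-type reductive alkylation); protonation at C8 gives the trans B/C fusion (8α-H anti to the 9β-methyl), and the regiodefined C14 enolate is alkylated on the α face, anti to the 1,3-related axial 9β-methyl, which sets the quaternary C14 (14β-methyl).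

Step 15
Reactants: 28 methyl 2,3-dimethoxy-13-oxo-13,18-seco-24,27-dinorfriedela-1,3,5(10),18-tetraen-29-oate
Product: 29 methyl 2,3-dimethoxy-13-oxo-13,18-seco-24,27-dinorfriedela-1,3,5(10),6,18-pentaen-29-oate
Conditions: DDQ (1.1 equiv), 1,4-dioxane, 60 °C
Reagents that add atoms: none
Why: DDQ dehydrogenation; hydride abstraction from the benzylic C6 para to the C2 methoxy group and proton loss from C7 give the styrene, the quaternary C9 blocks aromatization, and the ring-E alkene has no allylic hydrogen.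

Step 16
Reactants: 29 methyl 2,3-dimethoxy-13-oxo-13,18-seco-24,27-dinorfriedela-1,3,5(10),6,18-pentaen-29-oate
Product: 30 methyl 2,3-dihydroxy-13-oxo-13,18-seco-24,27-dinorfriedela-1,3,5(10),6,18-pentaen-29-oate
Conditions: BBr3 (3 equiv), CH2Cl2, −78 to −10 °C; aq. NaHCO3; kept under argon
Reagents that add atoms: none
Why: Lewis-acid cleavage of both aryl methyl ethers at low temperature, where the hindered tertiary methyl ester, the ketone and the alkenes should survive.

Step 17
Reactants: 31 (S)-(+)-carvone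
Product: 32 (2S,5S)-2-methyl-5-(prop-1-en-2-yl)cyclohexan-1-one (trans-dihydrocarvone)
Conditions: LiBH(s-Bu)3, THF, −78 °C; then NaOMe (cat.), MeOH, rt
Reagents that add atoms: none
Why: conjugate hydride reduction of the enone, then base equilibration of the α-methyl centre to the diequatorial trans isomer, which sets the future C10′ relative to C7′; the minor cis isomer is removed by chromatography.

Step 18
Reactants: 32 (2S,5S)-2-methyl-5-(prop-1-en-2-yl)cyclohexan-1-one
Product: 33 ethyl (3S,6S)-3-methyl-2-oxo-6-(prop-1-en-2-yl)cycloheptane-1-carboxylate (C1 epimers and enol)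
Conditions: ethyl diazoacetate, BF3·OEt2, Et2O, 0 °C
Reagents that add atoms: ethyl diazoacetate CCOC(=O)C=[N+]=[N-]
Why: Lewis-acid-promoted diazoacetate ring expansion (Tiffeneau–Demjanov-type homologation) forms the seven-membered ring; the less substituted α-carbon migrates, so the new ester-bearing carbon (C5′) is inserted away from the methyl-bearing carbon.

Step 19
Reactants: 33 ethyl (3S,6S)-3-methyl-2-oxo-6-(prop-1-en-2-yl)cycloheptane-1-carboxylate
Product: 34 ethyl (3S,6S)-3-methyl-2-oxo-1-(3-oxobutan-2-yl)-6-(prop-1-en-2-yl)cycloheptane-1-carboxylate (diastereomers at C1 and in the side chain, both lost later)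
Conditions: NaH, THF/DMF, 0 °C; 3-bromobutan-2-one, NaI (cat.), rt
Reagents that add atoms: 3-bromobutan-2-one CC(Br)C(C)=O
Why: C-alkylation of the β-keto ester enolate with an α-bromo ketone gives the 1,4-diketone; only the doubly activated position is deprotonated, so C10′ is untouched.

Step 20
Reactants: 34 ethyl (3S,6S)-3-methyl-2-oxo-1-(3-oxobutan-2-yl)-6-(prop-1-en-2-yl)cycloheptane-1-carboxylate
Product: 37 (7′S,10′S)-guaia-4′,11′-dien-3′-one (1′-H epimers, which converge in step 21), via bicyclic enone ester 35 (not isolated), via enone acid 36 (not isolated)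
Conditions: KOt-Bu, t-BuOH, rt; then KOH, EtOH/H2O, reflux
Reagents that add atoms: none
Why: intramolecular aldol condensation closes the five-membered ring, then saponification and decarboxylation of the vinylogous β-keto acid with equilibration to the tetrasubstituted conjugated enone; enolization of the methyl ketone should outrun that of the hindered C10′ methine, which keeps C10′ intact.

Step 21
Reactants: 37 (7′S,10′S)-guaia-4′,11′-dien-3′-one
Product: 39 (7′S,10′S)-1′-hydroxyguaia-4′,11′-dien-3′-one (1′-OH drawn anti to the 10′-methyl), via silyl dienol ether 38 (not isolated)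
Conditions: Me3SiOTf, Et3N, CH2Cl2, 0 °C to rt; then mCPBA (1.0 equiv), NaHCO3, −40 °C; then 1 M HCl, THF, 0 °C
Reagents that add atoms: mCPBA OOC(=O)c1cccc(Cl)c1
Why: vinylogous Rubottom oxidation; the fully substituted extended dienol ether is the thermodynamic isomer and is oxidized at its γ-terminus (C1′) faster than the isopropenyl group, and the C1′ configuration is of no consequence because this centre is ionized in step 24.

Step 22
Reactants: 39 (7′S,10′S)-1′-hydroxyguaia-4′,11′-dien-3′-one
Product: 40 (3′R,7′S,10′S)-guaia-4′,11′-diene-1′,3′-diol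
Conditions: (S)-1-methyl-3,3-diphenyltetrahydro-1H,3H-pyrrolo[1,2-c][1,3,2]oxazaborole ((S)-Me-CBS, 0.3 equiv), catecholborane, toluene, −78 °C
Reagents that add atoms: none
Why: Corey–Bakshi–Shibata reduction; the catalyst differentiates the α-methyl alkenyl side (large) from the CH2 side (small) of the cyclopentenone and so sets C3′ under reagent control, independent of the remote C7′ and C10′, and catecholborane spares the isopropenyl group.

Step 23
Reactants: 30 methyl 2,3-dihydroxy-13-oxo-13,18-seco-24,27-dinorfriedela-1,3,5(10),6,18-pentaen-29-oate; 40 (3′R,7′S,10′S)-guaia-4′,11′-diene-1′,3′-diol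
Product: 41 2-O-[(3′S,7′S,10′S)-1′-hydroxyguaia-4′,11′-dien-3′-yl] ether of 30 (3-OH free)
Conditions: PPh3, DIAD, THF, 0 °C
Reagents that add atoms: none
Why: Mitsunobu etherification with inversion at the allylic C3′; the phenol oxygen on C2 (flanked by C1–H) should react in preference to the one on C3 (flanked by the C4 methyl), and the tertiary C1′ alcohol is inert.

Step 24
Reactants: 41 2-O-[(3′S,7′S,10′S)-1′-hydroxyguaia-4′,11′-dien-3′-yl] ether of 30
Product: 42 2-O,3-O-[(3′S,4′R,7′S,10′S)-guaia-1′(5′),11′-diene-3′,4′-diyl] cyclic diether of 30 (C2–O–C3′ and C3–O–C4′; the target with ring D open and C13 as ketone)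
Conditions: camphorsulfonic acid (10 mol %), CH2Cl2, 4 Å molecular sieves, −20 °C
Reagents that add atoms: none
Why: acid-catalysed allylic transposition and cycloetherification (SN1′); ionization of the tertiary allylic C1′ alcohol gives the C1′–C5′–C4′ allyl cation, which the tethered C3 phenol captures at C4′ in a 6-exo closure that can only be cis-fused, so C4′ is set by C3′ and the alkene ends at C1′=C5′.

Step 25
Reactants: 42 cyclic diether ketone
Product: 44 13-(methoxyoxalyloxy)-13,18-seco derivative of the target (methyl 2-oxo-2-[(C13)-oxy]acetate; 13α-methyl drawn), via lithium alkoxide 43 (not isolated)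
Conditions: CeCl3 (anhydrous), MeLi, THF, −78 °C; then ClC(O)CO2Me, −78 to 0 °C
Reagents that add atoms: methyllithium [Li]C; methyl chlorooxoacetate COC(=O)C(=O)Cl
Why: organocerium 1,2-addition to the hindered ketone without enolization or attack on the tertiary ester, then O-acylation of the alkoxide; the C13 configuration is irrelevant because this carbon becomes a planar radical.

Step 26
Reactants: 44 tertiary methyl oxalate
Product: 45 CNP0222748.2 (target)
Conditions: Bu3SnH (1.5 equiv, syringe pump), AIBN (0.2 equiv), toluene (high dilution), 100 °C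
Reagents that add atoms: none
Why: Bu3Sn• adds to the oxalate carbonyl and β-scission releases the planar tertiary C13 radical, which adds 6-exo-trig to C18 of the ring-E alkene; the secondary C19 radical then takes hydrogen from Bu3SnH, so the angular C13 methyl, the C13–C18 bond and the saturated ring E appear in one operation. The closest known reaction type is the Barton–McCombie-type deoxygenation of tertiary methyl oxalates combined with a tin hydride 6-exo alkyl radical cyclization onto an unactivated cycloalkene. Ring D should close through a chair-like transition state in which the C14–C15 bond and the forming C13–C18 bond are both equatorial on ring C, which leaves the C13 methyl axial and anti to the axial C14 methyl (trans C/D fusion, C13 controlled by C14). C18 is controlled by the quaternary C17: the two-carbon tether reaches only the alkene face on which it stands, which gives the cis D/E fusion with 18β-H. The step needs closure to outrun hydrogen transfer and 6-exo attack to beat 7-endo attack at C19; the fully substituted C14 and C17 preorganize the chain, slow addition keeps the stannane dilute, and the alkene has no allylic hydrogen because C17 and C20 are quaternary. The isopropenyl group, the tetrasubstituted guaiane alkene and the C6=C7 styrene are out of reach of the C13 radical and inert to the stannane.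

## Compound list

1 | 2,3-dimethoxytoluene | COc1cccc(C)c1OC | starting material
2 | succinic anhydride | O=C1CCC(=O)O1 | starting material
3 | 4-(3,4-dimethoxy-2-methylphenyl)-4-oxobutanoic acid | COc1ccc(C(=O)CCC(=O)O)c(C)c1OC | intermediate
4 | 4-(3,4-dimethoxy-2-methylphenyl)butanoic acid | COc1ccc(CCCC(=O)O)c(C)c1OC | intermediate
5 | 6,7-dimethoxy-5-methyl-3,4-dihydronaphthalen-1(2H)-one | COc1c(cc2c(c1C)CCCC2=O)OC | intermediate
6 | 6,7-dimethoxy-1,5-dimethyl-1,2,3,4-tetrahydronaphthalen-1-ol (racemic) | COc1c(cc2c(c1C)CCCC2(C)O)OC | intermediate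
7 | 6,7-dimethoxy-4,8-dimethyl-1,2-dihydronaphthalene | COc1c(cc2c(c1C)CCC=C2C)OC | intermediate
8 | 5,6-dimethoxy-4,7b-dimethyl-1a,2,3,7b-tetrahydronaphtho[1,2-b]oxirene (racemic) | COc1c(cc2c(c1C)CCC1OC21C)OC | intermediate
9 | 6,7-dimethoxy-1,5-dimethyl-3,4-dihydronaphthalen-2(1H)-one (racemic) | COc1c(cc2c(c1C)CCC(=O)C2C)OC | intermediate
10 | (S)-1-phenylethylamine | C[C@H](N)c1ccccc1 | starting material
11 | pent-1-en-3-one | CCC(=O)C=C | starting material
12 | N-[(S)-1-phenylethyl] ketimine of 9 | COc1c(cc2c(c1C)CCC(=N[C@@H](C)c1ccccc1)C2C)OC | intermediate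
13 | N-[(S)-1-phenylethyl] ketimine of 14 | COc1c(cc2c(c1C)CCC(=N[C@@H](C)c1ccccc1)[C@@]2(C)CCC(=O)CC)OC | intermediate
14 | (S)-6,7-dimethoxy-1,5-dimethyl-1-(3-oxopentyl)-3,4-dihydronaphthalen-2(1H)-one | COc1c(cc2c(c1C)CCC(=O)[C@@]2(C)CCC(=O)CC)OC | intermediate
15 | (R)-6,7-dimethoxy-1,4a,8-trimethyl-4,4a,9,10-tetrahydrophenanthren-2(3H)-one | COc1c(cc2c(c1C)CCC1=C(C)C(=O)CC[C@]12C)OC | intermediate
16 | 3-methylbut-2-enal | CC(C)=CC=O | starting material
17 | (E)-3-methylbuta-1,3-dien-1-yl acetate | CC(=O)O/C=C/C(C)=C | intermediate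
18 | methacrolein | CC(=C)C=O | starting material
19 | (1S,6R)-6-formyl-3,6-dimethylcyclohex-2-en-1-yl acetate | CC(=O)O[C@H]1C=C(C)CC[C@@]1(C)C=O | intermediate
20 | (1R,2S)-2-acetoxy-1,4-dimethylcyclohex-3-ene-1-carboxylic acid | CC(=O)O[C@H]1C=C(C)CC[C@@]1(C)C(=O)O | intermediate
21 | methyl (1R,2S)-2-acetoxy-1,4-dimethylcyclohex-3-ene-1-carboxylate | CC(=O)O[C@H]1C=C(C)CC[C@@]1(C)C(=O)OC | intermediate
22 | trimethylsilyl ketene acetal of 21 | C=C(O[Si](C)(C)C)O[C@H]1C=C(C)CC[C@@]1(C)C(=O)OC | intermediate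
23 | trimethylsilyl ester of 24 | C[Si](C)(C)OC(=O)C[C@]1(C)C=C[C@](C)(C(=O)OC)CC1 | intermediate
24 | 2-[(1R,4R)-4-(methoxycarbonyl)-1,4-dimethylcyclohex-2-en-1-yl]acetic acid | OC(=O)C[C@]1(C)C=C[C@](C)(C(=O)OC)CC1 | intermediate
25 | methyl (1R,4R)-4-(2-hydroxyethyl)-1,4-dimethylcyclohex-2-ene-1-carboxylate | OCC[C@]1(C)C=C[C@](C)(C(=O)OC)CC1 | intermediate
26 | methyl (1R,4R)-4-(2-iodoethyl)-1,4-dimethylcyclohex-2-ene-1-carboxylate | ICC[C@]1(C)C=C[C@](C)(C(=O)OC)CC1 | intermediate
27 | lithium C13-enolate from 15 (8α-H) | COc1c(cc2c(c1C)CC[C@H]1[C@@]2(C)CCC([O-])=C1C)OC.[Li+] | intermediate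
28 | methyl 2,3-dimethoxy-13-oxo-13,18-seco-24,27-dinorfriedela-1,3,5(10),18-tetraen-29-oate | COc1c(cc2c(c1C)CC[C@H]1[C@@]2(C)CCC(=O)[C@]1(C)CC[C@]3(C)C=C[C@](C)(C(=O)OC)CC3)OC | intermediate
29 | methyl 2,3-dimethoxy-13-oxo-13,18-seco-24,27-dinorfriedela-1,3,5(10),6,18-pentaen-29-oate | COc1c(cc2c(c1C)C=C[C@H]1[C@@]2(C)CCC(=O)[C@]1(C)CC[C@]3(C)C=C[C@](C)(C(=O)OC)CC3)OC | intermediate
30 | methyl 2,3-dihydroxy-13-oxo-13,18-seco-24,27-dinorfriedela-1,3,5(10),6,18-pentaen-29-oate | Oc1c(cc2c(c1C)C=C[C@H]1[C@@]2(C)CCC(=O)[C@]1(C)CC[C@]3(C)C=C[C@](C)(C(=O)OC)CC3)O | intermediate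
31 | (S)-(+)-carvone | CC1=CC[C@@H](CC1=O)C(C)=C | starting material
32 | (2S,5S)-2-methyl-5-(prop-1-en-2-yl)cyclohexan-1-one | C[C@H]1CC[C@@H](CC1=O)C(C)=C | intermediate
33 | ethyl (3S,6S)-3-methyl-2-oxo-6-(prop-1-en-2-yl)cycloheptane-1-carboxylate (C1 epimers) | C[C@H]1CC[C@@H](CC(C(=O)OCC)C1=O)C(C)=C | intermediate
34 | ethyl (3S,6S)-3-methyl-2-oxo-1-(3-oxobutan-2-yl)-6-(prop-1-en-2-yl)cycloheptane-1-carboxylate (diastereomer mixture) | C[C@H]1CC[C@@H](CC(C(=O)OCC)(C(C)C(C)=O)C1=O)C(C)=C | intermediate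
35 | ethyl (7′S,10′S)-3′-oxoguaia-1′,11′-diene-5′-carboxylate (4′,5′ epimers) | C[C@H]1CC[C@@H](CC2(C(=O)OCC)C(C)C(=O)C=C12)C(C)=C | intermediate
36 | (7′S,10′S)-3′-oxoguaia-1′,11′-diene-5′-carboxylic acid (4′,5′ epimers) | C[C@H]1CC[C@@H](CC2(C(=O)O)C(C)C(=O)C=C12)C(C)=C | intermediate
37 | (7′S,10′S)-guaia-4′,11′-dien-3′-one (1′-H epimers) | C[C@H]1CC[C@@H](CC2=C(C)C(=O)CC12)C(C)=C | intermediate
38 | (7′S,10′S)-3′-(trimethylsilyloxy)guaia-1′(5′),3′,11′-triene | C[C@H]1CC[C@@H](CC2=C1CC(O[Si](C)(C)C)=C2C)C(C)=C | intermediate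
39 | (7′S,10′S)-1′-hydroxyguaia-4′,11′-dien-3′-one | C[C@H]1CC[C@@H](CC2=C(C)C(=O)C[C@@]12O)C(C)=C | intermediate
40 | (3′R,7′S,10′S)-guaia-4′,11′-diene-1′,3′-diol | C[C@H]1CC[C@@H](CC2=C(C)[C@H](O)C[C@@]12O)C(C)=C | intermediate
41 | 2-O-[(3′S,7′S,10′S)-1′-hydroxyguaia-4′,11′-dien-3′-yl] ether of 30 | C=C(C)[C@H]1CC[C@H](C)[C@]2(O)C[C@H](Oc3cc4c(c(C)c3O)C=C[C@H]3[C@@]4(C)CCC(=O)[C@]3(C)CC[C@]5(C)C=C[C@](C)(C(=O)OC)CC5)C(C)=C2C1 | intermediate
42 | 2-O,3-O-[(3′S,4′R,7′S,10′S)-guaia-1′(5′),11′-diene-3′,4′-diyl] cyclic diether of 30 | C=C(C)[C@H]1CC[C@H](C)C2=C(C1)[C@@]1(C)Oc3c(cc4c(c3C)C=C[C@H]3[C@@]4(C)CCC(=O)[C@]3(C)CC[C@]5(C)C=C[C@](C)(C(=O)OC)CC5)O[C@H]1C2 | intermediate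
43 | lithium 13-alkoxide (13α-methyl) from 42 | C=C(C)[C@H]1CC[C@H](C)C2=C(C1)[C@@]1(C)Oc3c(cc4c(c3C)C=C[C@H]3[C@@]4(C)CC[C@@](C)([O-])[C@]3(C)CC[C@]5(C)C=C[C@](C)(C(=O)OC)CC5)O[C@H]1C2.[Li+] | intermediate
44 | 13-(methoxyoxalyloxy)-13,18-seco-18-ene precursor of the target | C=C(C)[C@H]1CC[C@H](C)C2=C(C1)[C@@]1(C)Oc3c(cc4c(c3C)C=C[C@H]3[C@@]4(C)CC[C@@](C)(OC(=O)C(=O)OC)[C@]3(C)CC[C@]5(C)C=C[C@](C)(C(=O)OC)CC5)O[C@H]1C2 | intermediate
45 | CNP0222748.2 | C=C(C)[C@H]1CC[C@H](C)C2=C(C1)[C@@]1(C)Oc3c(cc4c(c3C)C=C[C@H]3[C@@]4(C)CC[C@@]4(C)[C@@H]5C[C@](C)(C(=O)OC)CC[C@]5(C)CC[C@]34C)O[C@H]1C2 | target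

## Step count and risks

Total step count: 26. Longest linear sequence: 14 steps (steps 1–7, 14–16, 23–26).

Steps most likely to fail:

1. Step 26 (ring D closure). Hydrogen transfer from the stannane to the tertiary C13 radical may outrun the hindered 6-exo closure, giving simple deoxygenation, or the closure may go through the cis-C/D transition state. Fallback, from 42, generating the same radical without a fast hydrogen donor:
   - Corey–Chaykovsky methylene transfer (Me3S+ I−, n-BuLi, THF, −10 °C) should give the 13-spiro-epoxide F1.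
   - Cp2TiCl (trivalent titanium, made from Cp2TiCl2 and Zn dust, THF, rt) opens the epoxide homolytically to the tertiary C13 radical, which has time for the 6-exo closure before capture by a second Cp2TiCl; protonation on work-up should give the ring-D-closed 27-hydroxy compound F2.
   - Barton–McCombie deoxygenation through the S-methyl xanthate F3 (NaH, CS2, MeI; then Bu3SnH, AIBN, toluene, 100 °C) returns to 45.

2. Step 14 (fragment union). Proton transfer between enolate 27 and the product, together with slow SN2 attack on the unactivated iodide, may give the non-alkylated trans ketone or alkylation at C12. Fallback, using a faster electrophile: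
   - Alcohol 25 is oxidized with Dess–Martin periodinane (CH2Cl2, rt) to methyl (1R,4R)-1,4-dimethyl-4-(2-oxoethyl)cyclohex-2-ene-1-carboxylate F4.
   - Enolate 27, made from 15 as in step 14, is trapped with F4 at −78 °C in an aldol addition to give the 15-hydroxy ketone F5 (C15 epimers).
   - Acylation with 1,1′-thiocarbonyldiimidazole gives the imidazolyl thiocarbonate F6, and Barton–McCombie reduction (Bu3SnH, AIBN, toluene, 90 °C) returns to 28.

3. Step 21 (γ-hydroxylation). The silyloxycyclopentadiene 38 may isomerize or dimerize, or the peracid may attack the α-carbon or the isopropenyl group. Fallback, from 37, avoiding the C1′ alcohol: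
   - CBS reduction as in step 22 should give (3′R)-guaia-4′,11′-dien-3′-ol F7.
   - Mitsunobu etherification with catechol 30 (PPh3, DIAD) gives the 2-O-(guaia-4′,11′-dien-3′-yl) ether F8.
   - mCPBA (CH2Cl2, 0 °C) epoxidizes the tetrasubstituted C4′=C5′ alkene anti to the aryloxy group, and the free C3 phenol opens the epoxide at C4′ in situ (6-exo, inversion) to the cis-fused 5′-hydroxy benzodioxane F9.
   - Dehydration of the tertiary alcohol with Burgess reagent (benzene, 50 °C) toward C1′ returns to 42; the regiochemistry of this elimination is the weak point of the fallback.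

Further compounds
F1 | step 26 | 13-spiro-epoxide of 42 (epoxide CH2 α) | C=C(C)[C@H]1CC[C@H](C)C2=C(C1)[C@@]1(C)Oc3c(cc4c(c3C)C=C[C@H]3[C@@]4(C)CC[C@]6(CO6)[C@]3(C)CC[C@]5(C)C=C[C@](C)(C(=O)OC)CC5)O[C@H]1C2
F2 | step 26 | 27-hydroxy derivative of 45 | C=C(C)[C@H]1CC[C@H](C)C2=C(C1)[C@@]1(C)Oc3c(cc4c(c3C)C=C[C@H]3[C@@]4(C)CC[C@@]4(CO)[C@@H]5C[C@](C)(C(=O)OC)CC[C@]5(C)CC[C@]34C)O[C@H]1C2
F3 | step 26 | S-methyl xanthate of F2 | C=C(C)[C@H]1CC[C@H](C)C2=C(C1)[C@@]1(C)Oc3c(cc4c(c3C)C=C[C@H]3[C@@]4(C)CC[C@@]4(COC(=S)SC)[C@@H]5C[C@](C)(C(=O)OC)CC[C@]5(C)CC[C@]34C)O[C@H]1C2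
F4 | step 14 | methyl (1R,4R)-1,4-dimethyl-4-(2-oxoethyl)cyclohex-2-ene-1-carboxylate | O=CC[C@]1(C)C=C[C@](C)(C(=O)OC)CC1
F5 | step 14 | 15-hydroxy derivative of 28 (C15 epimers) | COc1c(cc2c(c1C)CC[C@H]1[C@@]2(C)CCC(=O)[C@]1(C)C(O)C[C@]3(C)C=C[C@](C)(C(=O)OC)CC3)OC
F6 | step 14 | O-(imidazol-1-ylthiocarbonyl) derivative of F5 | COc1c(cc2c(c1C)CC[C@H]1[C@@]2(C)CCC(=O)[C@]1(C)C(OC(=S)n1ccnc1)C[C@]3(C)C=C[C@](C)(C(=O)OC)CC3)OC
F7 | step 21 | (3′R,7′S,10′S)-guaia-4′,11′-dien-3′-ol (1′-H epimers) | C[C@H]1CC[C@@H](CC2=C(C)[C@H](O)CC12)C(C)=C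
F8 | step 21 | 2-O-[(3′S,7′S,10′S)-guaia-4′,11′-dien-3′-yl] ether of 30 | C=C(C)[C@H]1CC[C@H](C)C2C[C@H](Oc3cc4c(c(C)c3O)C=C[C@H]3[C@@]4(C)CCC(=O)[C@]3(C)CC[C@]5(C)C=C[C@](C)(C(=O)OC)CC5)C(C)=C2C1
F9 | step 21 | 5′-hydroxy-1′,5′-dihydro derivative of 42 | C=C(C)[C@H]1CC[C@H](C)C2[C@@](O)(C1)[C@@]1(C)Oc3c(cc4c(c3C)C=C[C@H]3[C@@]4(C)CCC(=O)[C@]3(C)CC[C@]5(C)C=C[C@](C)(C(=O)OC)CC5)O[C@H]1C2
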